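At early times the adducts form fast: in the green run at 0.417 min, mono adduct stands at 44.7% and bis adduct at 5.9% of the substrate charged. If mono adduct holds one reagent unit and bis adduct two, these readings already hold 85.3% of green's reagent.

| flask | substrate | reagent | remark | time |
|---|---|---|---|---|
| green | 0.80 M | 0.53 M | run made earlier |  |
| teal | 0.80 M | 1.3 M | run made earlier |  |
| amber | 0.80 M | 2.3 M | run made earlier |  |
| birch | 0.80 M | 2.40 M |  | 6.0 min |
| cedar | 0.80 M | 0.640 M |  | 6.0 min |

| run | time / min | bis adduct / % | mono adduct / % |
|---|---|---|---|
| green | 0.417 | 5.9 | 44.7 |
| green | 1.00 | 3.6 | 36.5 |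
| green | 2.00 | 2.0 | 27.6 |
| green | 3.00 | 0.8 | 22.0 |
| green | 4.00 | 1.1 | 17.6 |
| teal | 0.833 | 32.6 | 29.0 |
| teal | 1.50 | 28.5 | 18.4 |
| teal | 2.50 | 24.8 | 12.3 |
| teal | 3.00 | 23.2 | 9.7 |
| teal | 4.00 | 20.7 | 6.8 |
| amber | 0.833 | 54.7 | 15.8 |
| amber | 1.50 | 47.4 | 11.7 |
| amber | 2.50 | 42.0 | 7.9 |
| amber | 3.00 | 39.3 | 7.1 |
| amber | 4.00 | 35.2 | 5.4 |

(standard deviation of a reading: 0.5 percentage points)



- which of these holds the largest part of the substrate at the end of birch (substrate / mono adduct / bis adduct)
- which of these holds the largest part of the substrate at the end of cedar (substrate / mono adduct / bis adduct)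
- final bis adduct in cedar, as a percentage of the substrate charged

So I count turnovers. The first turnover of a substrate costs one reagent, and E, the reagent charged per substrate charged, is the number of first turnovers on offer. If that step runs one way and its reagent stays in what it makes, then E below one leaves a part of the substrate unturned. For cedar, one minus E gives 20.0%, the untouched share, with reagent as the limiting reagent. Green's mono adduct is lower than this at 4.00 min, at 17.6%, and falling, so I expect substrate to lead in cedar.

Birch has E of 3.00, so it has no such share. If the first step runs one way, amber's substrate can stand no higher after 0.833 min than the 29.5% that its first reading leaves unaccounted for. Amber's bis adduct still reads 35.2% at 4.00 min, which is more than that. The 59.4% missing from amber's last reading must then be partly an unseen product, and since birch's charge lies close to amber's, I expect bis adduct to lead in birch.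

The forecast names substrate for birch, so we part there. It names substrate for cedar and gives 1.3% of bis adduct, within 0.5% to 3%, on the ground that “Cedar lies just above green”.

    substrate + reagent → mono adduct + by-product (k = 0.460 M⁻¹ s⁻¹)
    reagent + mono adduct ⇌ bis adduct + by-product (K = 3.00, k = 0.140 M⁻¹ s⁻¹)
    mono adduct + by-product → side product (k = 0.0220 M⁻¹ s⁻¹)

Cedar ends with 0.609% of bis adduct, and substrate leads there among the three asked species, while bis adduct leads in birch at 31.0%. Birch's substrate stands at 0%, and its side product at 65.2%. Cedar's substrate stands at 20.7% against the untouched share of 20.0%, with reagent at 0.0512% of its own charge. A neighbouring flask, like cedar but with 0.26 M of reagent, has an untouched share of 67.5%, and at 6.00 min it holds 67.7% of its substrate.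

The earlier runs and the new flask are calculated from invented constants.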